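**Assumptions**
- Kazinol B is taken as the (2S) chroman, as drawn in the SMILES.
- 2,4-Dihydroxybenzyl alcohol (2) is assumed to be purchasable. If not, it is one NaBH4 reduction of 2,4-dihydroxybenzaldehyde, which would make the route 7 steps.

**Retrosynthetic overview**
- Kazinol B (1) is disconnected at the chroman ring, C4–C4a and C2–O, as a formal inverse-demand oxa-Diels–Alder. The diene is the o-quinone methide derived from 2,4-dihydroxybenzyl alcohol (2), and the dienophile is the electron-rich styrene 3. A chiral phosphoric acid sets C2, and the chroman ring is formed last.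
- Styrene 3 comes from aldehyde 4 by methylenation. The prenyl group of 4 comes from the allyl arene 5 by cross-metathesis.
- Compound 5 comes from bis-ether 6 in one pot: propargyl-Claisen/6π-electrocyclisation forms the 2,2-dimethylchromene ring, and aromatic Claisen rearrangement places the allyl group.
- Compound 6 comes from mono-propargyl ether 7, which comes from 3,4-dihydroxybenzaldehyde (8). Allyl bromide (10), 3-chloro-3-methylbut-1-yne (9), 2-methyl-2-butene (11) and Ph3PCH3Br (12) supply the extra carbons.

**Step 1**
Reactants: 8 (3,4-dihydroxybenzaldehyde), 9 (3-chloro-3-methylbut-1-yne)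
Product: 7 (3-hydroxy-4-[(2-methylbut-3-yn-2-yl)oxy]benzaldehyde)
Conditions: K2CO3, KI, DMF, 60 °C
Reagents that add atoms: 9, 3-chloro-3-methylbut-1-yne, CC(C)(Cl)C#C
Why: Williamson etherification is selective for the more acidic 4-OH (para to CHO, pKa ~7.5) over the 3-OH, so only O4 carries the propargyl group; no stereocentre is involved.

**Step 2**
Reactants: 7, 10 (allyl bromide)
Product: 6 (3-allyloxy-4-[(2-methylbut-3-yn-2-yl)oxy]benzaldehyde)
Conditions: K2CO3, acetone, reflux
Reagents that add atoms: 10, allyl bromide, C=CCBr
Why: simple O-allylation of the remaining phenol (Williamson ether synthesis).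

**Step 3**
Reactants: 6
Product: 5 (7-allyl-8-hydroxy-2,2-dimethyl-2H-chromene-6-carbaldehyde)
Conditions: PhNEt2, 205 °C, sealed tube, 3 h
Reagents that add atoms: none
Why: the aryl propargyl ether undergoes Claisen rearrangement, a [1,5]-H shift and 6π-oxa-electrocyclisation at the only free ortho carbon (C5), giving the chromene. The allyl aryl ether undergoes aromatic Claisen rearrangement at its only free ortho carbon (C2, since C4 carries oxygen), leaving the free 8-OH. Both rearrangements are thermal and give the regiochemistry required by the target.

**Step 4**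
Reactants: 5, 11 (2-methyl-2-butene)
Product: 4 (8-hydroxy-2,2-dimethyl-7-(3-methylbut-2-enyl)-2H-chromene-6-carbaldehyde)
Conditions: Hoveyda–Grubbs II (5 mol%), 1,4-benzoquinone (10 mol%), 2-methyl-2-butene (20 equiv), CH2Cl2, 40 °C
Reagents that add atoms: 11, 2-methyl-2-butene, CC=C(C)C
Why: cross-metathesis converts the terminal allyl group into the linear prenyl group with loss of propene. The hindered cyclic chromene alkene is inert, and benzoquinone suppresses Ru–H isomerisation of the allyl group.

**Step 5**
Reactants: 4, 12 (methyltriphenylphosphonium bromide)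
Product: 3 (8-hydroxy-2,2-dimethyl-7-prenyl-6-vinyl-2H-chromene)
Conditions: 12 (3 equiv), KOtBu (3.5 equiv), THF, 0 °C to rt
Reagents that add atoms: 12, Ph3P⁺CH3 Br⁻, C[P+](c1ccccc1)(c1ccccc1)c1ccccc1.[Br-] (supplies the CH2)
Why: Wittig methylenation. The extra base deprotonates the 8-OH, which is meta to the CHO and does not deactivate it. Prenyl and chromene alkenes are unaffected.

**Step 6 (key step)**
Reactants: 3, 2 (2,4-dihydroxybenzyl alcohol)
Product: 1 ((S)-Kazinol B)
Conditions: (S)-TRIP-type chiral phosphoric acid (10 mol%), 4 Å MS, toluene, 40 °C; 2 (2 equiv) added by syringe pump over 10 h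
Reagents that add atoms: none
Why: mild acid ionises the 2,4-dihydroxybenzyl alcohol to the dearomatised o-quinone methide (a protonated o-QM/benzyl cation). The 4-alkoxystyrene 3 attacks it through its terminal CH2, giving a para-alkoxy-stabilised benzylic cation. The tethered 2-OH closes this cation in the enantiodetermining step inside the chiral phosphate ion pair, forming C2 and the chroman ring.
Proposed new method: the closest known reaction is the chiral phosphoric acid-catalysed inverse-demand oxa-Diels–Alder of in situ o-QMs with electron-rich alkenes (vinyl ethers, enamides, vinylindoles); here a simple 4-alkoxystyrene is the alkene. The catalyst antipode that delivers 2S is chosen by a small screen, with (S)-TRIP assumed here. The stereocentre is not touched afterwards.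

**Compound list**
1 | (S)-Kazinol B | CC(C)=CCc1c([C@@H]2CCc3ccc(O)cc3O2)cc2c(c1O)OC(C)(C)C=C2 | target
2 | 2,4-dihydroxybenzyl alcohol | OCc1ccc(O)cc1O | starting material
3 | 8-hydroxy-2,2-dimethyl-7-prenyl-6-vinyl-2H-chromene | C=Cc1cc2C=CC(C)(C)Oc2c(O)c1CC=C(C)C | intermediate
4 | 8-hydroxy-2,2-dimethyl-7-prenyl-2H-chromene-6-carbaldehyde | CC(C)=CCc1c(C=O)cc2C=CC(C)(C)Oc2c1O | intermediate
5 | 7-allyl-8-hydroxy-2,2-dimethyl-2H-chromene-6-carbaldehyde | CC1(C)C=Cc2cc(C=O)c(CC=C)c(O)c2O1 | intermediate
6 | 3-allyloxy-4-[(2-methylbut-3-yn-2-yl)oxy]benzaldehyde | C=CCOc1cc(C=O)ccc1OC(C)(C)C#C | intermediate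
7 | 3-hydroxy-4-[(2-methylbut-3-yn-2-yl)oxy]benzaldehyde | O=Cc1ccc(OC(C)(C)C#C)c(O)c1 | intermediate
8 | 3,4-dihydroxybenzaldehyde | O=Cc1ccc(O)c(O)c1 | starting material
9 | 3-chloro-3-methylbut-1-yne | CC(C)(Cl)C#C | starting material (reagent)
10 | allyl bromide | C=CCBr | starting material (reagent)
11 | 2-methyl-2-butene | CC=C(C)C | starting material (reagent)
12 | methyltriphenylphosphonium bromide | C[P+](c1ccccc1)(c1ccccc1)c1ccccc1.[Br-] | starting material (reagent)

**Step count:** 6 steps in total, and the longest linear sequence is also 6 steps (8 → 7 → 6 → 5 → 4 → 3 → 1).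

**Three steps most likely to fail**
1. **Step 6 (o-QM/styrene [4+2]).** Possible failures are low ee, Friedel–Crafts attack of the o-QM on the free phenol ring (para to the 8-OH), o-QM oligomerisation, and cation–olefin cyclisation onto the ortho prenyl group.
   - Fallback: Claisen–Schmidt condensation of aldehyde 4 with 2,4-dihydroxyacetophenone gives the chalcone. Bifunctional-catalyst asymmetric oxa-Michael cyclisation then gives the (S)-flavanone, and acid-free C4 deoxygenation (tosylhydrazone, catecholborane/NaOAc) completes the synthesis.
2. **Step 3 (one-pot double thermal rearrangement).** The two rearrangements may compete or decompose at 205 °C, giving mixtures or low yield.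
   - Fallback: form the chromene by phenylboronate-mediated condensation of a 4-OH aldehyde with prenal, and then install the ortho substituent separately.
3. **Step 4 (cross-metathesis on the free phenol).** The allyl group may isomerise to a propenyl arene, or the Ru catalyst may be poisoned by the phenol.
   - Fallback: skip the allyl/CM sequence. Prepare the 8-hydroxychromene aldehyde by propargyl-Claisen alone, then do ortho-selective C-prenylation of its magnesium phenoxide with prenyl bromide.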